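**Retrosynthetic overview**
- The target, robinetinidol-(4α→2')-leucorobinetinidin, is cut at its only interflavanyl bond, C4 of ring C of the upper unit to C2' of ring B of the lower unit: an upper C4 cation plus a lower pyrogallol arene.
- Both halves are the same flavanonol, (+)-dihydrorobinetin 1. Reduction gives diol 2, which ionises to quinone methide 3; unchanged 1 is the nucleophile. Their protecting-group-free union gives ketone 4, and reduction of its lower C4 ketone gives target 5.
- Enabling feature: in the upper unit O7 of ring A is para and O1 ortho to C4a, so C4 ionises readily. In the lower unit ring B is a pyrogallol whose C2' (equivalent to C6') is ortho to O3' and para to O5'.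
- The lower unit is carried at the C4 ketone oxidation level, so its ring A (O7 and O1 conjugated to C=O) is not nucleophilic and its C4 cannot ionise. The last step removes this device.
- No ring is formed: rings A, B and C of both units arrive intact in 1.

Key step: step 2

Remark: (+)-dihydrorobinetin, the (2R,3R)-flavanonol, is taken as a purchasable enantiopure compound; the C2 and C3 stereocentres of both units come from it.

Step 1
Reactants: 1 (+)-dihydrorobinetin
Product: 2 (+)-leucorobinetinidin, the (2R,3S,4R) 2,3-trans-3,4-trans flavan-3,4-diol
Conditions: NaBH4, EtOH, 0 °C to rt, N2; then AcOH to pH 6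
Reagents that add atoms: none
Why: Sodium borohydride reduction of the aryl ketone of a 2,3-trans flavanonol should deliver hydride axially to the β face of C4 (the face of H-2, anti to H-3) and give mainly the 3,4-trans diol, and the C4 configuration formed here is erased anyway when C4 ionises in step 2.

Step 2
Reactants: 2 (+)-leucorobinetinidin; 1 (+)-dihydrorobinetin
Product: 4 robinetinidol-(4α→2')-dihydrorobinetin, via ring A para-quinone methide 3 (not isolated)
Conditions: 1 (5 equiv), 0.1 M aq. HCl/1,4-dioxane (1:1), 2 added over 6 h, N2, 25 °C
Reagents that add atoms: none
Why: Acid-promoted loss of the C4 hydroxyl of 2, assisted by the para O7 and ortho O1 lone pairs of ring A, gives the C4 benzylic cation (para-quinone methide 3 in its protonated form), which C2' of the pyrogallol ring B of 1 captures in an SN1 Friedel–Crafts alkylation followed by rearomatisation. The closest known reaction type is the acid-catalysed condensation of a flavan-3,4-diol with a phenolic nucleus used to assemble proanthocyanidins. No ring is closed; the step is an intermolecular union of two unprotected C15 units that creates the whole C30 skeleton. The new C4 stereocentre is controlled by the adjacent C3 stereocentre of the 2,3-trans cation: the arene should approach quasi-axially on the α face, anti to the β 3-OH, to give the 3,4-trans (4α, 4S) adduct, with the minor 3,4-cis epimer removed by chromatography. The step needs site selectivity for ring B of 1, which the substrate secures because the C4 carbonyl of 1 deactivates its ring A, C2' and C6' are equivalent by rotation about the C2–C1' bond, and O-alkylation is reversible in acid while C-alkylation is not. Self-condensation of 2 through its own ring A is held back by the excess of 1 and the slow addition of 2, and the excess 1 is recovered.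

Step 3
Reactants: 4 robinetinidol-(4α→2')-dihydrorobinetin
Product: 5 robinetinidol-(4α→2')-leucorobinetinidin (target)
Conditions: NaBH4, EtOH, 0 °C to rt, N2; then AcOH to pH 6, Sephadex LH-20
Reagents that add atoms: none
Why: Sodium borohydride reduction of the only carbonyl, the ring C ketone of the flavanonol unit, should again deliver hydride axially to the β face of the lower C4 (anti to the axial H-3), placing the new hydroxyl equatorial and trans to the 3-OH (lower C4 = R), while the near-neutral quench keeps the new benzylic carbinol from ionising.

**Compound list**
1 | (+)-dihydrorobinetin, (2R,3R)-3,7-dihydroxy-2-(3,4,5-trihydroxyphenyl)-2,3-dihydro-4H-chromen-4-one | O=C1c2ccc(O)cc2O[C@H](c2cc(O)c(O)c(O)c2)[C@H]1O | starting material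
2 | (+)-leucorobinetinidin, (2R,3S,4R)-2-(3,4,5-trihydroxyphenyl)-3,4-dihydro-2H-chromene-3,4,7-triol | Oc1cc(cc(O)c1O)[C@H]1Oc2cc(O)ccc2[C@@H](O)[C@@H]1O | intermediate
3 | ring A para-quinone methide, (2R,3S)-3-hydroxy-2-(3,4,5-trihydroxyphenyl)-2,3-dihydro-7H-chromen-7-one (conjugate base of the C4 cation; not isolated) | O=C1C=CC2=C[C@H](O)[C@@H](c3cc(O)c(O)c(O)c3)OC2=C1 | intermediate
4 | robinetinidol-(4α→2')-dihydrorobinetin, (2R,3R)-3,7-dihydroxy-2-{3,4,5-trihydroxy-2-[(2R,3S,4S)-3,7-dihydroxy-2-(3,4,5-trihydroxyphenyl)-3,4-dihydro-2H-chromen-4-yl]phenyl}-2,3-dihydro-4H-chromen-4-one | Oc1ccc2c(c1)O[C@H](c1cc(O)c(O)c(O)c1)[C@@H](O)[C@@H]2c1c([C@H]2Oc3cc(O)ccc3C(=O)[C@@H]2O)cc(O)c(O)c1O | intermediate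
5 | robinetinidol-(4α→2')-leucorobinetinidin, (2R,3S,4R)-2-{3,4,5-trihydroxy-2-[(2R,3S,4S)-3,7-dihydroxy-2-(3,4,5-trihydroxyphenyl)-3,4-dihydro-2H-chromen-4-yl]phenyl}-3,4-dihydro-2H-chromene-3,4,7-triol | Oc1ccc2c(c1)O[C@H](c1cc(O)c(O)c(O)c1)[C@@H](O)[C@@H]2c1c([C@H]2Oc3cc(O)ccc3[C@@H](O)[C@@H]2O)cc(O)c(O)c1O | target

Total step count: 3. Longest linear sequence: 3 steps (1 to 2 to 4 to 5; 1 enters a second time in step 2).

**Steps most likely to fail**

Step 2. The cation may be consumed by self-condensation of 2 through its own ring A, and by further alkylation of ring A of the upper unit of the product, faster than ring B of 1 captures it; facial selectivity at C4 may also be modest. The fallback sets out from 2. Acid-catalysed thiolysis (phenylmethanethiol, AcOH, EtOH, 60 °C) should convert it into 4α-benzylsulfanylrobinetinidol F1, a storable C4 thioether that does not ionise on its own (either C4 epimer serves). Treating F1 with AgBF4 in THF at 0 °C in the presence of excess 1 should then release the C4 cation irreversibly, by thiophilic activation in an aprotic medium and only where the nucleophile is already present. This replaces equilibrium ionisation in aqueous acid and comes back to the route at 4.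

Step 3. Facial selectivity at the lower C4 may erode because the ortho-substituted ring B now crowds the β face of ring C, and the basic medium may open ring C of the flavanonol unit before reduction. The fallback sets out from 4 and replaces intermolecular, sterically governed hydride attack by intramolecular delivery. Me4NBH(OAc)3 in MeCN/AcOH at −20 °C should bind the β 3-OH of the flavanonol unit and pass hydride to the β face of the adjacent C4 carbonyl (Saksena–Evans reduction of an α-hydroxy ketone). This should give the 3,4-trans diol under non-basic conditions. It comes back at 5 and makes no new compound (F0).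

Step 1. Diol 2 is its own electrophile and nucleophile, so it may be lost by acid-triggered self-condensation during quench and concentration. The fallback sets out from 1. After reduction with NaBH4 in MeOH the diol is not isolated; the methanolic solution is acidified with HCl to pH 2 so that solvent methanol captures the cation. This should give 4-O-methylleucorobinetinidin F2, a benzylic methyl ether that should survive concentration and chromatography (either C4 epimer serves). Under the conditions of step 2, F2 should ionise to 3 with loss of methanol, and the route is rejoined at 4.

**Further compounds**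
F1 | step 2 | 4α-benzylsulfanylrobinetinidol, (2R,3R,4R)-4-(benzylsulfanyl)-2-(3,4,5-trihydroxyphenyl)-3,4-dihydro-2H-chromene-3,7-diol | Oc1cc(cc(O)c1O)[C@H]1Oc2cc(O)ccc2[C@@H](SCc2ccccc2)[C@@H]1O
F0 | step 3 | none | none
F2 | step 1 | 4-O-methylleucorobinetinidin, (2R,3S,4R)-4-methoxy-2-(3,4,5-trihydroxyphenyl)-3,4-dihydro-2H-chromene-3,7-diol | Oc1cc(cc(O)c1O)[C@H]1Oc2cc(O)ccc2[C@@H](OC)[C@@H]1O
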